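**Strategy**

The route rests on cutting two neighbouring arene bonds at once: C3–C3a of the dihydrofuran ring and C4–CHO of the benzo ring. Because C3a and C4 are adjacent benzo-ring carbons that carry C3 and the first side-chain carbon, an aryne across C3a–C4 can insert into the C3–formyl bond of an α-formyl ester held through O1 and C2. One operation thus closes the dihydrofuran ring, places the aldehyde at C4 and defines C3. The precursor is an enantioenriched β-aryloxy α-formyl ester (as its silyl enol ether) whose aryloxy ring carries silyl at C4 and triflate at C3a; C2 comes from an asymmetric ketone hydrogenation and Mitsunobu inversion.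

Key step: step 12

Remark 1: formyl ester 17 should exist largely as its hydroxymethylene enol and is drawn as the aldehyde tautomer; enolisation at C2 changes the descriptor of the benzylic carbon from 3S (17) to 3R (enol ether 18, enolate 19), because C2 then outranks the aryl group, while the spatial arrangement stays the same.

Remark 2: the double-bond geometry of enol ether 18 and of enolates 16, 19 and 21 has no bearing on the outcome and is left open.

**Route**

Step 1
Reactants: 1 pyrogallol
Product: 2 2,2-diphenyl-1,3-benzodioxol-4-ol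
Conditions: Ph2CCl2, neat, 170 °C
Reagents that add atoms: dichlorodiphenylmethane, ClC(Cl)(c1ccccc1)c1ccccc1
Why: Ketalisation of a catechol unit with a gem-dichloride (diphenylmethylene ketal formation); only an adjacent pair of hydroxyls can close the five-membered ring, and by symmetry either pair leaves one terminal hydroxyl free.

Step 2
Reactants: 2 2,2-diphenyl-1,3-benzodioxol-4-ol
Product: 3 2,2-diphenyl-1,3-benzodioxol-4-yl N-isopropylcarbamate
Conditions: i-PrNCO, Et3N (cat.), CH2Cl2, rt
Reagents that add atoms: isopropyl isocyanate, CC(C)N=C=O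
Why: Base-catalysed addition of the phenol to an isocyanate (carbamoylation) installs a strong ortho-directing group that can later be removed under mild amine conditions.

Step 3
Reactants: 3 2,2-diphenyl-1,3-benzodioxol-4-yl N-isopropylcarbamate
Product: 7 2,2-diphenyl-5-(trimethylsilyl)-1,3-benzodioxol-4-yl N-isopropylcarbamate, via N-silyl carbamate 4 (not isolated), via aryllithium 5 (not isolated), via bis-silyl carbamate 6 (not isolated)
Conditions: TBSOTf, TMEDA, Et2O, 0 °C → rt; n-BuLi, TMEDA, −78 °C; TMSCl, −78 °C → rt; aq. NaHSO4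
Reagents that add atoms: chlorotrimethylsilane, C[Si](C)(C)Cl
Why: Directed ortho-metalation: after in situ N-silylation the carbamate directs lithiation to C5, its only free ortho position, in preference to C7 next to the weaker ketal oxygen, TMSCl traps the aryllithium, and the N-silyl group is lost on acidic work-up.

Step 4
Reactants: 7 2,2-diphenyl-5-(trimethylsilyl)-1,3-benzodioxol-4-yl N-isopropylcarbamate
Product: 9 2,2-diphenyl-5-(trimethylsilyl)-1,3-benzodioxol-4-yl trifluoromethanesulfonate, via silylphenol 8 (not isolated)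
Conditions: Et2NH, DBU, MeCN, 40 °C; then PhNTf2, rt
Reagents that add atoms: N-phenylbis(trifluoromethanesulfonimide), O=S(=O)(N(c1ccccc1)S(=O)(=O)C(F)(F)F)C(F)(F)F
Why: Amine-induced E1cB cleavage of the N-monoalkyl carbamate (the isocyanate is scavenged by Et2NH as a urea) followed by O-sulfonylation of the hindered phenoxide gives the ortho-silylaryl triflate in one flask.

Step 5
Reactants: 9 2,2-diphenyl-5-(trimethylsilyl)-1,3-benzodioxol-4-yl trifluoromethanesulfonate
Product: 10 2,3-dihydroxy-6-(trimethylsilyl)phenyl trifluoromethanesulfonate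
Conditions: H2 (1 atm), Pd/C, EtOAc, rt
Reagents that add atoms: none
Why: Hydrogenolysis of the doubly benzylic C–O bonds of the ketal over palladium in neutral solvent frees the catechol, while the aryl triflate and the aryl–silicon bond should be inert under base-free conditions.

Step 6
Reactants: 10 2,3-dihydroxy-6-(trimethylsilyl)phenyl trifluoromethanesulfonate
Product: 11 3-(benzyloxy)-2-hydroxy-6-(trimethylsilyl)phenyl trifluoromethanesulfonate (2-benzyloxy-6-triflyloxy-5-trimethylsilylphenol)
Conditions: NaH (2.1 equiv), DMF, 0 °C; BnBr (1.0 equiv), 0 °C; 1 M HCl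
Reagents that add atoms: benzyl bromide, BrCc1ccccc1
Why: Regioselective Williamson etherification through the catechol dianion: the oxyanion remote from the triflate is the less stabilised and less hindered one and should take the single equivalent of benzyl bromide, leaving the more acidic, flanked hydroxyl free.

Step 7
Reactants: 12 3,4-bis(benzyloxy)benzaldehyde
Product: 13 methyl 3-[3,4-bis(benzyloxy)phenyl]-3-oxopropanoate
Conditions: N2CHCO2Me, NbCl5 (5 mol %), CH2Cl2, rt
Reagents that add atoms: methyl diazoacetate, COC(=O)C=[N+]=[N-]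
Why: Roskamp homologation: Lewis-acid-catalysed addition of the diazo ester to the aldehyde, 1,2-hydride shift and loss of N2 give the β-keto ester directly.

Step 8
Reactants: 13 methyl 3-[3,4-bis(benzyloxy)phenyl]-3-oxopropanoate
Product: 14 methyl (3R)-3-[3,4-bis(benzyloxy)phenyl]-3-hydroxypropanoate
Conditions: H2 (50 atm), RuCl2[(S)-BINAP] (cat.), MeOH, 50 °C
Reagents that add atoms: none
Why: Noyori asymmetric hydrogenation of a β-keto ester: chelation of the keto ester to the BINAP–ruthenium hydride fixes the face of hydride delivery, and the (S)-ligand should give the (R)-carbinol (the aryl group outranks CH2CO2Me, so the descriptor is opposite to that of the alkyl series).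

Step 9
Reactants: 11 3-(benzyloxy)-2-hydroxy-6-(trimethylsilyl)phenyl trifluoromethanesulfonate; 14 methyl (3R)-3-[3,4-bis(benzyloxy)phenyl]-3-hydroxypropanoate
Product: 15 methyl (3S)-3-[2-(benzyloxy)-6-(trifluoromethylsulfonyloxy)-5-(trimethylsilyl)phenoxy]-3-[3,4-bis(benzyloxy)phenyl]propanoate
Conditions: PPh3, DIAD, toluene, 0 °C → rt
Reagents that add atoms: none
Why: Mitsunobu etherification: the acidic phenol (ortho triflate) protonates the betaine and displaces the oxyphosphonium group by SN2 with inversion, turning the (R)-alcohol into the (S)-aryl ether, and the apolar solvent is chosen to disfavour ionisation of the electron-rich benzylic centre.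

Step 10
Reactants: 15 methyl (3S)-3-[2-(benzyloxy)-6-(trifluoromethylsulfonyloxy)-5-(trimethylsilyl)phenoxy]-3-[3,4-bis(benzyloxy)phenyl]propanoate
Product: 17 methyl (3S)-3-[2-(benzyloxy)-6-(trifluoromethylsulfonyloxy)-5-(trimethylsilyl)phenoxy]-3-[3,4-bis(benzyloxy)phenyl]-2-formylpropanoate, via lithium enolate 16 (not isolated)
Conditions: LiN(i-Pr)2, THF, −78 °C, 5 min; HCO2CH2CF3, −78 °C; AcOH, −78 °C
Reagents that add atoms: 2,2,2-trifluoroethyl formate, O=COCC(F)(F)F
Why: Crossed Claisen condensation (α-formylation) of the preformed lithium enolate with a highly reactive formate at −78 °C, chosen so that formylation outruns β-elimination of the aryloxide, which a sodium hydride/methyl formate formylation at higher temperature would invite; C3 is not touched.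

Step 11
Reactants: 17 methyl (3S)-3-[2-(benzyloxy)-6-(trifluoromethylsulfonyloxy)-5-(trimethylsilyl)phenoxy]-3-[3,4-bis(benzyloxy)phenyl]-2-formylpropanoate
Product: 18 methyl (3R)-3-[2-(benzyloxy)-6-(trifluoromethylsulfonyloxy)-5-(trimethylsilyl)phenoxy]-3-[3,4-bis(benzyloxy)phenyl]-2-[(tert-butyldimethylsilyloxy)methylidene]propanoate
Conditions: TBSCl, imidazole, CH2Cl2, 0 °C
Reagents that add atoms: tert-butyldimethylsilyl chloride, CC(C)(C)[Si](C)(C)Cl
Why: O-silylation of the acidic hydroxymethylene enol gives a silyl enol ether that has no acidic proton and cannot form the enolate until fluoride is added.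

Step 12
Reactants: 18 methyl (3R)-3-[2-(benzyloxy)-6-(trifluoromethylsulfonyloxy)-5-(trimethylsilyl)phenoxy]-3-[3,4-bis(benzyloxy)phenyl]-2-[(tert-butyldimethylsilyloxy)methylidene]propanoate
Product: 22 methyl (2S,3S)-7-(benzyloxy)-2-[3,4-bis(benzyloxy)phenyl]-4-formyl-2,3-dihydro-1-benzofuran-3-carboxylate, via aryne enolate 19 (not isolated), via cyclobutenoxide 20 (not isolated), via ester enolate 21 (not isolated)
Conditions: CsF, 18-crown-6, THF, 0 °C → rt; MeOH, rt; AcOH
Reagents that add atoms: none
Why: Proposed new method: fluoride removes both silyl groups, so that the formyl ester enolate and the C3a–C4 aryne (triflate leaving from C3a) appear together in 19; the enolate carbon C3 adds to C3a, the resulting C4 carbanion adds to the neighbouring formyl carbon to give the four-membered alkoxide 20, and cleavage of the C3–CHO bond releases the C4 aldehyde and the C3 ester enolate 21, the closest known reaction being the fluoride-promoted insertion of arynes into the α-carbon–acyl bond of β-keto esters (acyl-alkylation), here made intramolecular with formyl as the migrating group. The dihydrofuran ring closes in a 5-exo-dig sense onto the in-plane π bond of the aryne (C4 stays outside the new ring), and the transient four-membered ring forms by 4-exo-trig addition to the C=O group. C2 is not involved, and C3 is set when 21 is protonated under equilibrating conditions (MeOH, then AcOH), the C2 aryl group directing CO2Me to the trans position (2S,3S), while ring-opening of 21 by loss of O1 is the reverse of a 5-endo-trig closure and should be slow. The step needs carbon attack at C3a although a 3-alkoxyaryne normally takes nucleophiles at the distal carbon C4; the three-atom tether C3–C2–O1 secures this, since only the five-membered ring is within reach and attack through either enolate oxygen would need a seven-membered ring. It also needs formyl transfer to outrun protonation of the C4 carbanion and aryne capture to outrun loss of aryloxide from the enolate, which the silyl enol ether (no acidic proton, enolate and aryne unmasked at the same time) and the aprotic medium are meant to secure. Alkoxide 20 shares C3a with a four-, a five- and a six-membered ring and is therefore strained, so it is expected to be short-lived, and this is where the route carries its risk.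

Step 13
Reactants: 23 (R)-3-(3,4-dihydroxyphenyl)lactic acid (danshensu)
Product: 24 benzyl (2R)-3-[3,4-bis(benzyloxy)phenyl]-2-hydroxypropanoate
Conditions: BnBr, K2CO3, DMF, rt
Reagents that add atoms: benzyl bromide, BrCc1ccccc1
Why: Carbonate-mediated O-alkylation (Williamson etherification of the two phenols and alkylation of the carboxylate); the secondary alcohol is not ionised by K2CO3 and the stereocentre should not enolise under these conditions.

Step 14
Reactants: 24 benzyl (2R)-3-[3,4-bis(benzyloxy)phenyl]-2-hydroxypropanoate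
Product: 25 3-{[(2R)-1-(benzyloxy)-3-[3,4-bis(benzyloxy)phenyl]-1-oxopropan-2-yl]oxy}-3-oxopropanoic acid
Conditions: Meldrum's acid, toluene, 100 °C
Reagents that add atoms: Meldrum's acid (2,2-dimethyl-1,3-dioxane-4,6-dione), CC1(C)OC(=O)CC(=O)O1
Why: Thermal alcoholysis of Meldrum's acid: the alcohol opens the cyclic acylal and acetone is lost, giving the malonic acid half-ester without base or coupling agent.

Step 15
Reactants: 22 methyl (2S,3S)-7-(benzyloxy)-2-[3,4-bis(benzyloxy)phenyl]-4-formyl-2,3-dihydro-1-benzofuran-3-carboxylate; 25 3-{[(2R)-1-(benzyloxy)-3-[3,4-bis(benzyloxy)phenyl]-1-oxopropan-2-yl]oxy}-3-oxopropanoic acid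
Product: 27 methyl (2S,3S)-7-(benzyloxy)-4-[(1E)-3-{[(2R)-1-(benzyloxy)-3-[3,4-bis(benzyloxy)phenyl]-1-oxopropan-2-yl]oxy}-3-oxoprop-1-en-1-yl]-2-[3,4-bis(benzyloxy)phenyl]-2,3-dihydro-1-benzofuran-3-carboxylate, via arylidene malonate 26 (not isolated)
Conditions: pyridine, piperidine (cat.), 55 °C
Reagents that add atoms: none
Why: Knoevenagel–Doebner condensation with a malonic half-ester: amine-catalysed condensation at the C4 aldehyde gives arylidene malonate 26, whose decarboxylation in pyridine gives the (E)-cinnamate, and the trans-dihydrobenzofuran is the thermodynamic C3 epimer and should not be at risk.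

Step 16
Reactants: 27 methyl (2S,3S)-7-(benzyloxy)-4-[(1E)-3-{[(2R)-1-(benzyloxy)-3-[3,4-bis(benzyloxy)phenyl]-1-oxopropan-2-yl]oxy}-3-oxoprop-1-en-1-yl]-2-[3,4-bis(benzyloxy)phenyl]-2,3-dihydro-1-benzofuran-3-carboxylate
Product: 28 monomethyl lithospermate
Conditions: BCl3, C6HMe5, CH2Cl2, −78 °C; MeOH
Reagents that add atoms: none
Why: Lewis-acid debenzylation: BCl3 cleaves the five aryl benzyl ethers and the benzyl ester at low temperature while pentamethylbenzene traps the benzyl cations by Friedel–Crafts alkylation, so that the alkene (which rules out hydrogenolysis), the methyl ester, the cinnamate ester and the benzylic C2–O1 bond should be spared.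

**Compound list**

1 | pyrogallol | Oc1cccc(O)c1O | starting material
2 | 2,2-diphenyl-1,3-benzodioxol-4-ol | Oc1cccc2OC(c3ccccc3)(c3ccccc3)Oc12 | intermediate
3 | 2,2-diphenyl-1,3-benzodioxol-4-yl N-isopropylcarbamate | CC(C)NC(=O)Oc1cccc2OC(c3ccccc3)(c3ccccc3)Oc12 | intermediate
4 | 2,2-diphenyl-1,3-benzodioxol-4-yl N-(tert-butyldimethylsilyl)-N-isopropylcarbamate (not isolated) | CC(C)N(C(=O)Oc1cccc2OC(c3ccccc3)(c3ccccc3)Oc12)[Si](C)(C)C(C)(C)C | intermediate
5 | 5-lithio derivative of 4 (not isolated) | [Li]c1ccc2OC(c3ccccc3)(c3ccccc3)Oc2c1OC(=O)N(C(C)C)[Si](C)(C)C(C)(C)C | intermediate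
6 | 2,2-diphenyl-5-(trimethylsilyl)-1,3-benzodioxol-4-yl N-(tert-butyldimethylsilyl)-N-isopropylcarbamate (not isolated) | CC(C)N(C(=O)Oc1c([Si](C)(C)C)ccc2OC(c3ccccc3)(c3ccccc3)Oc12)[Si](C)(C)C(C)(C)C | intermediate
7 | 2,2-diphenyl-5-(trimethylsilyl)-1,3-benzodioxol-4-yl N-isopropylcarbamate | CC(C)NC(=O)Oc1c([Si](C)(C)C)ccc2OC(c3ccccc3)(c3ccccc3)Oc12 | intermediate
8 | 2,2-diphenyl-5-(trimethylsilyl)-1,3-benzodioxol-4-ol (not isolated) | Oc1c([Si](C)(C)C)ccc2OC(c3ccccc3)(c3ccccc3)Oc12 | intermediate
9 | 2,2-diphenyl-5-(trimethylsilyl)-1,3-benzodioxol-4-yl trifluoromethanesulfonate | C[Si](C)(C)c1ccc2OC(c3ccccc3)(c3ccccc3)Oc2c1OS(=O)(=O)C(F)(F)F | intermediate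
10 | 2,3-dihydroxy-6-(trimethylsilyl)phenyl trifluoromethanesulfonate | Oc1ccc([Si](C)(C)C)c(OS(=O)(=O)C(F)(F)F)c1O | intermediate
11 | 3-(benzyloxy)-2-hydroxy-6-(trimethylsilyl)phenyl trifluoromethanesulfonate | Oc1c(OCc2ccccc2)ccc([Si](C)(C)C)c1OS(=O)(=O)C(F)(F)F | intermediate
12 | 3,4-bis(benzyloxy)benzaldehyde | O=Cc1ccc(OCc2ccccc2)c(OCc2ccccc2)c1 | starting material
13 | methyl 3-[3,4-bis(benzyloxy)phenyl]-3-oxopropanoate | COC(=O)CC(=O)c1ccc(OCc2ccccc2)c(OCc2ccccc2)c1 | intermediate
14 | methyl (3R)-3-[3,4-bis(benzyloxy)phenyl]-3-hydroxypropanoate | COC(=O)C[C@@H](O)c1ccc(OCc2ccccc2)c(OCc2ccccc2)c1 | intermediate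
15 | methyl (3S)-3-[2-(benzyloxy)-6-(trifluoromethylsulfonyloxy)-5-(trimethylsilyl)phenoxy]-3-[3,4-bis(benzyloxy)phenyl]propanoate | COC(=O)C[C@H](Oc1c(OCc2ccccc2)ccc([Si](C)(C)C)c1OS(=O)(=O)C(F)(F)F)c1ccc(OCc2ccccc2)c(OCc2ccccc2)c1 | intermediate
16 | lithium enolate of 15 (not isolated) | COC(O[Li])=C[C@H](Oc1c(OCc2ccccc2)ccc([Si](C)(C)C)c1OS(=O)(=O)C(F)(F)F)c1ccc(OCc2ccccc2)c(OCc2ccccc2)c1 | intermediate
17 | methyl (3S)-3-[2-(benzyloxy)-6-(trifluoromethylsulfonyloxy)-5-(trimethylsilyl)phenoxy]-3-[3,4-bis(benzyloxy)phenyl]-2-formylpropanoate (C2 enolised) | COC(=O)C(C=O)[C@H](Oc1c(OCc2ccccc2)ccc([Si](C)(C)C)c1OS(=O)(=O)C(F)(F)F)c1ccc(OCc2ccccc2)c(OCc2ccccc2)c1 | intermediate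
18 | methyl (3R)-3-[2-(benzyloxy)-6-(trifluoromethylsulfonyloxy)-5-(trimethylsilyl)phenoxy]-3-[3,4-bis(benzyloxy)phenyl]-2-[(tert-butyldimethylsilyloxy)methylidene]propanoate | COC(=O)C(=CO[Si](C)(C)C(C)(C)C)[C@H](Oc1c(OCc2ccccc2)ccc([Si](C)(C)C)c1OS(=O)(=O)C(F)(F)F)c1ccc(OCc2ccccc2)c(OCc2ccccc2)c1 | intermediate
19 | cesium enolate of the formyl ester with the C3a–C4 aryne (not isolated) | COC(=O)C(=C[O-])[C@H](OC1=C(OCc2ccccc2)C=CC#C1)c1ccc(OCc2ccccc2)c(OCc2ccccc2)c1.[Cs+] | intermediate
20 | cesium benzocyclobutenoxide bridging C3 and C4 (not isolated; configuration at C3 and at the carbinolate carbon left open) | COC(=O)C12C([O-])c3ccc(OCc4ccccc4)c(O[C@@H]1c1ccc(OCc4ccccc4)c(OCc4ccccc4)c1)c32.[Cs+] | intermediate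
21 | cesium C3 ester enolate of 22 (not isolated) | COC([O-])=C1c2c(C=O)ccc(OCc3ccccc3)c2O[C@@H]1c1ccc(OCc2ccccc2)c(OCc2ccccc2)c1.[Cs+] | intermediate
22 | methyl (2S,3S)-7-(benzyloxy)-2-[3,4-bis(benzyloxy)phenyl]-4-formyl-2,3-dihydro-1-benzofuran-3-carboxylate | COC(=O)[C@H]1c2c(C=O)ccc(OCc3ccccc3)c2O[C@@H]1c1ccc(OCc2ccccc2)c(OCc2ccccc2)c1 | intermediate
23 | (R)-3-(3,4-dihydroxyphenyl)lactic acid (danshensu) | O[C@H](Cc1ccc(O)c(O)c1)C(=O)O | starting material
24 | benzyl (2R)-3-[3,4-bis(benzyloxy)phenyl]-2-hydroxypropanoate | O[C@H](Cc1ccc(OCc2ccccc2)c(OCc2ccccc2)c1)C(=O)OCc1ccccc1 | intermediate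
25 | 3-{[(2R)-1-(benzyloxy)-3-[3,4-bis(benzyloxy)phenyl]-1-oxopropan-2-yl]oxy}-3-oxopropanoic acid | OC(=O)CC(=O)O[C@H](Cc1ccc(OCc2ccccc2)c(OCc2ccccc2)c1)C(=O)OCc1ccccc1 | intermediate
26 | arylidene malonic acid half-ester from 22 and 25 (not isolated) | COC(=O)[C@H]1c2c(C=C(C(=O)O)C(=O)O[C@H](Cc3ccc(OCc4ccccc4)c(OCc4ccccc4)c3)C(=O)OCc3ccccc3)ccc(OCc3ccccc3)c2O[C@@H]1c1ccc(OCc2ccccc2)c(OCc2ccccc2)c1 | intermediate
27 | hexabenzyl-protected monomethyl lithospermate (full name in step 15) | COC(=O)[C@H]1c2c(/C=C/C(=O)O[C@H](Cc3ccc(OCc4ccccc4)c(OCc4ccccc4)c3)C(=O)OCc3ccccc3)ccc(OCc3ccccc3)c2O[C@@H]1c1ccc(OCc2ccccc2)c(OCc2ccccc2)c1 | intermediate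
28 | monomethyl lithospermate, (2S,3S) at the dihydrobenzofuran, (R) at the lactate carbon, (E)-alkene | COC(=O)[C@H]1c2c(/C=C/C(=O)O[C@H](Cc3ccc(O)c(O)c3)C(=O)O)ccc(O)c2O[C@@H]1c1ccc(O)c(O)c1 | target

**Step count and risks**

Total steps: 16
Longest linear sequence: 12 steps (steps 1–6, 9–12, 15 and 16)

Steps most likely to fail:

1. Step 12. What may go wrong: the C4 carbanion is protonated (or attacks the ester instead) before the formyl group has migrated, so that only C3–C3a forms; or the enolate sheds the aryloxide before the aryne is generated, which breaks the chain and erodes C2. Fallback (known chemistry, imine-directed rhodium-catalysed intramolecular C–H alkylation), setting out from aldehyde 12 and coming back at 22: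
   - Corey–Fuchs olefination of 12 (CBr4, PPh3) gives 4-(2,2-dibromoethenyl)-1,2-bis(benzyloxy)benzene F1.
   - n-BuLi followed by ClCO2Me gives methyl 3-[3,4-bis(benzyloxy)phenyl]prop-2-ynoate F2.
   - Base-mediated conjugate addition of commercial 4-(benzyloxy)-3-hydroxybenzaldehyde (K2CO3, DMF) gives methyl (2Z)-3-[2-(benzyloxy)-5-formylphenoxy]-3-[3,4-bis(benzyloxy)phenyl]prop-2-enoate F3.
   - Condensation with (R)-1-aminoindane (or its enantiomer, whichever leads to the 2S series) gives the corresponding N-(indan-1-yl)imine F4.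
   - [RhCl(coe)2]2 with dicyclohexyl(ferrocenyl)phosphine in toluene at 75 °C should activate the C–H bond flanked by the imine and the ether oxygen and add it syn across the enol ether double bond; acidic hydrolysis of the imine then gives methyl (2S,3R)-7-(benzyloxy)-2-[3,4-bis(benzyloxy)phenyl]-4-formyl-2,3-dihydro-1-benzofuran-3-carboxylate F5, the cis isomer.
   - Epimerisation at C3 (DBU, or NaOMe in MeOH) leads to 22. This sequence needs neither the aryne nor the formyl ester.

2. Step 10. What may go wrong: β-elimination of the aryloxide from lithium enolate 16 (E1cB), which destroys the ether and the C3 stereocentre before formylation can occur. Fallback: the formyl carbon is brought in as a protected hydroxymethyl group before the ether is made, so that no simple ester enolate ever carries a β-aryloxy group. It sets out from 14 and comes back at 17: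
   - Fráter–Seebach hydroxymethylation of the dianion of 14 (LiN(i-Pr)2, 2.2 equiv, THF, −78 → −20 °C, then monomeric formaldehyde) should give the anti diol, methyl (2S,3R)-3-[3,4-bis(benzyloxy)phenyl]-3-hydroxy-2-(hydroxymethyl)propanoate F6.
   - Selective silylation of the primary hydroxyl (TESCl, imidazole, −20 °C) gives methyl (2S,3R)-3-[3,4-bis(benzyloxy)phenyl]-3-hydroxy-2-[(triethylsilyloxy)methyl]propanoate F7.
   - Mitsunobu etherification with 11 (PPh3, DIAD, toluene) gives the (2S,3S) aryl ether F8.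
   - PPTS in MeOH removes the silyl group to give the (2S,3S) primary alcohol F9.
   - Dess–Martin oxidation gives 17.

3. Step 9. What may go wrong: partial ionisation of the electron-rich benzylic oxyphosphonium ion (loss of enantiopurity) or elimination to the cinnamate, both favoured by the hindered phenol.

**Further compounds**

F1 | step 12 | 4-(2,2-dibromoethenyl)-1,2-bis(benzyloxy)benzene | BrC(Br)=Cc1ccc(OCc2ccccc2)c(OCc2ccccc2)c1
F2 | step 12 | methyl 3-[3,4-bis(benzyloxy)phenyl]prop-2-ynoate | COC(=O)C#Cc1ccc(OCc2ccccc2)c(OCc2ccccc2)c1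
F3 | step 12 | methyl (2Z)-3-[2-(benzyloxy)-5-formylphenoxy]-3-[3,4-bis(benzyloxy)phenyl]prop-2-enoate | COC(=O)/C=C(\Oc1cc(C=O)ccc1OCc1ccccc1)c1ccc(OCc2ccccc2)c(OCc2ccccc2)c1
F4 | step 12 | (E)-imine of F3 with (R)-1-aminoindane | COC(=O)/C=C(\Oc1cc(/C=N/[C@@H]2CCc3ccccc23)ccc1OCc1ccccc1)c1ccc(OCc2ccccc2)c(OCc2ccccc2)c1
F5 | step 12 | methyl (2S,3R)-7-(benzyloxy)-2-[3,4-bis(benzyloxy)phenyl]-4-formyl-2,3-dihydro-1-benzofuran-3-carboxylate | COC(=O)[C@@H]1c2c(C=O)ccc(OCc3ccccc3)c2O[C@@H]1c1ccc(OCc2ccccc2)c(OCc2ccccc2)c1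
F6 | step 10 | methyl (2S,3R)-3-[3,4-bis(benzyloxy)phenyl]-3-hydroxy-2-(hydroxymethyl)propanoate | COC(=O)[C@@H](CO)[C@@H](O)c1ccc(OCc2ccccc2)c(OCc2ccccc2)c1
F7 | step 10 | methyl (2S,3R)-3-[3,4-bis(benzyloxy)phenyl]-3-hydroxy-2-[(triethylsilyloxy)methyl]propanoate | COC(=O)[C@@H](CO[Si](CC)(CC)CC)[C@@H](O)c1ccc(OCc2ccccc2)c(OCc2ccccc2)c1
F8 | step 10 | methyl (2S,3S)-3-[2-(benzyloxy)-6-(trifluoromethylsulfonyloxy)-5-(trimethylsilyl)phenoxy]-3-[3,4-bis(benzyloxy)phenyl]-2-[(triethylsilyloxy)methyl]propanoate | COC(=O)[C@@H](CO[Si](CC)(CC)CC)[C@H](Oc1c(OCc2ccccc2)ccc([Si](C)(C)C)c1OS(=O)(=O)C(F)(F)F)c1ccc(OCc2ccccc2)c(OCc2ccccc2)c1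
F9 | step 10 | methyl (2S,3S)-3-[2-(benzyloxy)-6-(trifluoromethylsulfonyloxy)-5-(trimethylsilyl)phenoxy]-3-[3,4-bis(benzyloxy)phenyl]-2-(hydroxymethyl)propanoate | COC(=O)[C@@H](CO)[C@H](Oc1c(OCc2ccccc2)ccc([Si](C)(C)C)c1OS(=O)(=O)C(F)(F)F)c1ccc(OCc2ccccc2)c(OCc2ccccc2)c1
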